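The rate constants are invented; no experiment stands behind them.

Start with an easy step: read the flasks and what is asked.

| flask | Z | L | time | remark |
|---|---|---|---|---|
| Monday's | 0.047 M | 2.00 equiv | 40 h | everything together in a closed stirred flask, run for 40 h |
| Sunday's | 0.047 M | 2.00 equiv |  | a single well-mixed tank run continuously and read at steady state, 40 h in it on average |
| Saturday's | 0.047 M (fed, over 20.0 h) | 2.00 equiv | 40 h | a stirred flask in which Z is dosed at a steady rate over 20.0 h without added volume, worked up at 40 h |
| Thursday's | 0.047 M | 2.00 equiv (fed, over 20.0 h) | 40 h | all but L at the start; L goes in evenly over 20.0 h, the run ends at 40 h |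

    Z + L → Z.L (k1 = 3.64 × 10⁻⁴ M⁻¹ s⁻¹)
    Z + L → D (k2 = 1.90 × 10⁻⁴ M⁻¹ s⁻¹)
    L + Z.L → L.Z.L (k3 = 4.48 × 10⁻⁶ M⁻¹ s⁻¹)
    L + D → L.Z.L (k4 = 7.95 × 10⁻⁵ M⁻¹ s⁻¹)
    L + Z.L → G (k5 = 6.87 × 10⁻⁴ M⁻¹ s⁻¹)

- the stated concentrations are those of everything mixed, before any reaction; amounts are the same in each set-up
- the feed brings no volume worth counting
- run time (Monday's): 40 h

- the set-up with the highest share of Z.L in all that became Z.L or L.Z.L or G, at the outlet or at the end ("none" if the first two lie within 2 percentage points) (Monday's / Sunday's / Saturday's / Thursday's / none)
- share of Z.L in all that became Z.L or L.Z.L or G, at the outlet or at the end, Monday's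
- share of Z.L in all that became Z.L or L.Z.L or G, at the outlet or at the end, Sunday's
- share of Z.L in all that became Z.L or L.Z.L or G, at the outlet or at the end, Saturday's
- share of Z.L in all that became Z.L or L.Z.L or G, at the outlet or at the end, Thursday's

Ines and Tom dispute the winner. Ines watches L. At L as charged, step 5 alone halves Z.L in 3.0 h on Monday's, far shorter than the 40 h run. So she feeds L slowly. She takes L at half its charge during Thursday's feed, which stretches that half-life to 6.00 h. She names Thursday's.

Tom watches Z. Let z be the fraction of Z left. Each step that uses Z or Z.L carries one factor of L, so L drops out when those rates are divided. Two numbers remain. F = 0.657 is the part of used Z that becomes Z.L. The wear ratio w = 1.25 is the constants using Z.L, summed, over the constants using Z, summed. It is a selectivity factor.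

In a closed flask holding all its Z from the start, however L arrives, Z.L as a fraction of the Z charged is F(z − z^w)/(w − 1). This curve peaks at z = 40.9%, with Z.L at 21.5%. So Monday's and Thursday's ride one curve, and slow L merely delays Thursday's along it. On this curve, for closed flasks like these, more Z left means more Z.L below the peak.

Sunday's tank has its own balance: z = 1/(1 + u), where u is (k1 + k2) times L times the mean time. With L at its full 0.0940 M, u is 7.50 and z is 11.8%. Lower L leaves more. Tom expects a high share where much Z stays unused, so he names Sunday's.

The forecast, on Tom's side, gives 18.4% for Sunday's, 15.1% for Thursday's, 14.6% for Saturday's and 9.9% for Monday's, since “its low conversion preserves Z.L”.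

The flask gives Sunday's at 18.4%, with Thursday's at 15.1%, Saturday's at 14.7% and Monday's at 9.92%. Tom wins. Monday's kept 5.08% of its Z at 40.0 h; the curve turns that into 7.01%, and the flask held 7.03%. Ines gets the flask charged short. A neighbour of Monday's with 0.800 equiv of L kept 41.9% of its Z, close to the peak. There the curve gives 21.5%, and that flask held 21.5% of Z.L, a share of 54.5%.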